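In a one-step world, substrate meets reagent, becomes target, and the target waits for you; this flask has more exits than that.

    target → decomposed product (k1 = 0.035 s⁻¹)
    target ⇌ product in the second phase, rate k2*([target] - [product in the second phase]/K2) per volume of the first phase (K2 = 20, k2 = 0.018 s⁻¹)
    reagent in the reaction phase ⇌ reagent in the second phase, rate k3*([reagent in the reaction phase] - [reagent in the second phase]/K3) per volume of the first phase (K3 = 0.43, k3 = 0.076 s⁻¹)
    target ⇌ isomer of the product (K4 = 0.36, k4 = 0.0069 s⁻¹)
    target → over-reaction product (k5 = 0.011 s⁻¹)
    2 reagent in the reaction phase → homo dimer (k6 = 0.13 L mol⁻¹ s⁻¹)
    substrate + reagent in the reaction phase → target (k7 = 0.10 L mol⁻¹ s⁻¹)

substrate 0.40 M; reagent in the second phase 1.60 M; time 1.0 min; volume of the second phase over the first 2.0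

- amounts and yields of target count product in the second phase too
- a step written with two of one species runs at k times the square of its concentration and takes two of it each time
- in the second phase: reagent in the second phase, product in the second phase; everything else is in the first
- charges count per volume of the first phase; a concentration in a rate is the amount of a species over the volume of its own phase; every rate counts per litre of the first phase
- run time (flask): 1.0 min

- Thursday's: doubling the transfer coefficient of step 3, all else as stated
- Saturday's: doubling the transfer coefficient of step 2, all else as stated
- Wednesday's: doubling the amount of reagent in the second phase, all else as stated

- target and product in the second phase together at 1.0 min, in percent of the substrate charged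
- the change that raises the amount of target and product in the second phase together at 1.0 min, in percent of the substrate charged most ("none" if none brings more than 2 percentage points) (Thursday's / Saturday's / Wednesday's / none)
- amount of target and product in the second phase together at 1.0 min, in percent of the substrate charged, after Thursday's

The bench rule says to extract as you go. Take the partition ratio of 20 and a second phase 2.0 times the first, and 97.6% of the target sits in the second phase at balance, so you would expect a yield close to conversion. But that is a balance, and the target has to get there. Hold the transfer coefficient 0.018 s⁻¹ against the two losses in the first phase, decomposition at 0.035 s⁻¹ and over-reaction at 0.011 s⁻¹. The ratio, a selectivity factor, is 0.391, so passage is slower than loss. The rule needs that ratio far above one, and this flask is past the border.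

So follow one molecule of target in the first phase. I set aside the isomer, which can return, and the leak back from the second phase. The molecule then has three exits, and the chance that it reaches the second phase before it is destroyed is the transfer coefficient over the sum of the three constants, 28.1%: this is the escape chance. Saturday's raises it to 43.9%. Thursday's and Wednesday's leave it where it stands and alter how much target is made, so I commit to Saturday's. My reckoning stops there and gives no yield at the clock, since target still in the first phase counts in the yield and has not yet taken an exit.

The forecast gives 26.7%, and 24% after Thursday's, and picks Saturday's, since “extraction competes better against decay”.

The flask gives 26.7%, and 25.7% after Thursday's, with Saturday's best: it adds 8.6 percentage points, Wednesday's 2.6 points, Thursday's −0.97 points. The pace of the passage of target into the second phase is the main reason for the shortfall: with that hold-up taken away, the run gives 72.0%. At 1.00 min the second phase of the flask holds 27.8% of what has left by the three exits, against an escape chance of 28.1%. Left until 4.0 min, with 9.0% of the substrate still there, the escape chance times the converted part gives 25.6%, and that neighbour flask holds 23.8% as product in the second phase.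

All constants were chosen freely; the run is a simulation.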